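## The problem

The target (28) is a flavonol whose 3-hydroxychromen-4-one core (rings A and C) carries free hydroxyls at C5 and C7 and 3-methylbut-2-enyl (prenyl) groups at C6 and C8. Ring B at C2 is fused through O–C3' and C4' to a 2,2-dimethylpyran, so the C2 substituent is a 2,2-dimethyl-2H-chromen-7-yl group. The molecule has no stereocenter, so no center controls another and the whole task is one of placing substituents. Ring A is hexasubstituted, with oxygen on C5, C7 and C8a alternating with carbon on C6, C8 and C4a, and prenylating a preformed trioxygenated benzene spreads the five-carbon units over carbon and oxygen and gives mono-, di- and geminally alkylated mixtures. Ring B needs the pyran fused linearly (oxygen meta and vinyl carbon para to the flavone bond), which a sigmatropic route from a meta-substituted aryl propargyl ether does not guarantee. The two prenyl groups and the chromene double bond exclude hydrogenation, halogens, peracids and dioxiranes and add a neighbouring phenol under strong protic or Lewis acid to give chromans, so the C3 oxygen must come from an oxidant that attacks only an electron-poor alkene. The enabling feature is the strict O/C alternation around ring A. A vinylketene and an ynol ether deliver exactly this pattern: the C5 oxygen from the ketene carbonyl, the C6 prenyl and C7 oxygen from the alkyne, the C8 prenyl and C8a oxygen from the cyclobutenone, and C4a as the one unsubstituted carbon left for acylation.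

## Retrosynthesis

**Ring C last.** Removing two methoxymethyl groups leads from 28 to 27. In 27 the O1–C2 bond and the C3–O bond are cut together (Algar–Flynn–Oyamada transform) to give chalcone 26. Cutting its enone C=C bond (flavone C2–C3) gives methyl ketone 19 and aldehyde 25. The neighbouring cut, a Baker–Venkataraman type assembly, would need an oxygenated acyl unit and an acid-promoted cyclodehydration in the presence of three acid-sensitive alkenes. The chalcone route takes the C3 oxygen from an alkaline peroxide, which leaves isolated alkenes alone. Ketone 19 holds all of ring A and aldehyde 25 all of ring B, so the route converges here. The forward steps need base-stable protection on O5 and O7 and a 6-endo rather than 5-exo oxidative closure.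

**Ring B aldehyde.** The formyl–aryl bond of 25 is cut to bromide 23 (halogen–lithium exchange). Bromide 23 goes back through alcohol 22 to ketone 21 (dehydration, reduction). Cutting O1–C2 and C2–C3 of the pyranone in 21 (Kabbe transform) gives acetophenone 20. The para relation of bromine and acetyl in 20 fixes the later 7-position without ambiguity. A shorter thermal rearrangement of an aryl propargyl ether could close on either ortho carbon. Compound 20 is a commodity chemical, and the four steps are routine.

**Ring A ketone.** Compounds 19, 18 and 17 differ only in protecting groups. The two silyl ethers delivered by the ring synthesis sit ortho and para to the ketone and would not survive the hydroxide media of the aldol and oxidation steps. They are therefore exchanged: both are removed (18) and the para hydroxyl is recapped as an acetal (19). This leaves the one hydrogen-bonded hydroxyl that ring closure needs. Cutting the aryl–acetyl bond (C4a–C4) of 17 gives arene 15. Friedel–Crafts acylation is the obvious alternative but needs acid next to an ortho-prenyl phenol. Instead the single free hydroxyl of phenol 14 is capped as methoxymethyl ether 15 and used to direct lithiation to the only ring hydrogen. The forward reaction needs ring metalation to be faster than deprotonation of the benzylic-allylic CH2 groups, and no migration of the neighbouring silyl group.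

**Ring A (key disconnection).** Phenol 14 is cut at C5–C6, C7–C8 and C4a–C5 in flavone numbering (C1–C2, C3–C4 and C1–C6 of 14). This gives cyclobutenone 9 and siloxyalkyne 6. Compared with prenylating a finished ring, this cut fixes every substituent by the connectivity of two small pieces, each carrying one prenyl group. It also delivers the three oxygens already differentiated: one free, two silylated. The forward reaction is a thermal, neutral cascade. It requires the donor-substituted cyclobutenone to open, the ketene–alkyne (2+2) step to follow the polarity of the ynol ether, and the trisubstituted alkenes to remain spectators.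

**The two small pieces.** Cyclobutenone 9 is cut at C1–C2 and C3–C4 to the same alkyne 6 and ketene 8, the latter from diketene 7. Alkyne 6 is cut at the O–C(sp) bond to terminal enyne 3 (acetylide oxidation and silylation). Enyne 3 is cut at its sp3–sp bond to prenyl bromide 1 and ethynylmagnesium bromide 2. Because 6 serves twice, both partners of the key step come from one three-step sequence.

## Roads not taken

Alternative 1: All three five-carbon units are disconnected to aryl ethers. The two ring-A prenyl groups become 1,1-dimethylallyl ethers on O5 and O7 and the pyran becomes a 1,1-dimethylpropargyl ether on O3'. The precursor is 4-oxo-5,7-bis(2-methylbut-3-en-2-yloxy)-2-[3-(2-methylbut-3-yn-2-yloxy)phenyl]-4H-chromen-3-yl benzoate A1.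

- Forward key step: heating A1 with the Lewis acid Eu(fod)3 would give two aromatic (3,3) shifts to C6 and C8. On ring B, a propargyl Claisen shift, hydrogen shift and oxa-six-electron closure would form the pyran. The product is the target's 3-benzoate A2.
- Merits: the flavonol core is made first by classical chemistry with no sensitive alkene present. All five-carbon units arrive in one late operation. The step count would very probably be lower than in the chosen plan.
- Weak points: three regiochemical outcomes must be right at once. The O7 ether can move to C6 or C8, while the O5 ether can only go to C6, so the two compete for one site. The meta-substituted propargyl ether can close on C2' as well as C4'. Building A1 needs two tertiary allyl ethers beside one tertiary propargyl ether, one of them on the chelated, hindered O5.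
- Comparison: in step economy this road is better. The chosen plan offsets this because every ring-A substituent is fixed by bond connectivity in the key step and the ring-B fusion by the bromine position in 20, so no isomer separation is expected.

Alternative 2: Ring B is disconnected at C1'–C2' and C5'–C6'. The precursors are 2-acetyl-3,5,7-tris(methoxymethoxy)-6,8-bis(3-methylbut-2-enyl)-4H-chromen-4-one A3 and 3-(ethoxymethylidene)-6-methylhept-5-en-2-one A4.

- Forward key step: the lithium enolate of A3 adds to A4 with loss of ethoxide. Aldol condensation of the enone methyl group onto the acetyl carbonyl then closes and aromatizes ring B. The product is 2-[3-hydroxy-4-(3-methylbut-2-enyl)phenyl]-3,5,7-tris(methoxymethoxy)-6,8-bis(3-methylbut-2-enyl)-4H-chromen-4-one A5.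
- Merits: the 3'-oxygen/4'-carbon pattern of ring B is unambiguous, and the route is convergent.
- Weak points: A3 already contains the hexasubstituted ring A with both prenyl groups, so the main problem is assumed solved, not addressed. A 2-acyl-3-oxygenated chromone is harder to reach than a chalcone. Its enolate must add to A4 faster than nucleophiles attack the chromone C2. After A5, an oxidative prenyl-phenol cyclization to the chromene and three deprotections remain.
- Comparison: ring-B regiocontrol equals that of the chosen plan but costs a more elaborate precursor. The chosen plan handles ring B in four routine steps and reserves its key step for ring A, where the difficulty lies.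

Alternative 3: Ring A is disconnected into two esters: ethyl 2-acetyl-5-methylhex-4-enoate A6 and ethyl 5-methylhex-4-enoate A7.

- Forward key step: the dianion of A6 is acylated at its terminal carbon by A7. The resulting 3,5-dioxo ester undergoes Dieckmann closure to 2,4-bis(3-methylbut-2-enyl)benzene-1,3,5-triol A8.
- Merits: it shares the logic of the chosen plan, building ring A from open-chain pieces with both prenyl groups in place. It uses cheaper reagents and needs neither ketene gas nor a peroxide-derived ynolate. In cost, safety and scalability it is the better road.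
- Weak points: 3,5-dioxo esters readily close through oxygen to 4-hydroxy-2-pyrones, which diverts material from the carbocycle. Acylating a dianion with an enolizable ester loses material to proton transfer. A8 is an unprotected, air-sensitive triol, so every oxygen must then be protected and one unveiled again before acylation and ring-C closure.
- Comparison: the chosen plan offsets the simpler reagents with a pericyclic cascade that has no pyrone diversion, and with product 14, which is stable and already differentiated (one free hydroxyl for direction, two silyl ethers). Step counts to ketone 19 would be similar.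

Key step: step 4

## Route

Remark: 28 has no stereocenter. The only stereocenters met on the way (C4 of 11, C4 of 22) are racemic and are erased in the same or the next step. Ketene 8 is assumed to be generated from 7 by cracking immediately before use; each molecule of 7 gives two molecules of 8, and the gas is used in excess.

Step 1
Reactants: 1 1-bromo-3-methylbut-2-ene; 2 ethynylmagnesium bromide
Product: 3 5-methylhex-4-en-1-yne
Conditions: 2 (excess), CuCl (5 mol %), THF, 0 °C to rt; fractional distillation
Reagents that add atoms: none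
Why: CuCl-catalysed coupling of an alkynyl Grignard reagent with a primary allylic bromide; attack at the unhindered CH2 terminus (SN2) should give the skipped enyne and not the tertiary SN2' isomer.

Step 2
Reactants: 3 5-methylhex-4-en-1-yne
Product: 6 triisopropyl[(5-methylhex-4-en-1-ynyl)oxy]silane, via lithium acetylide 4 (not isolated), via lithium ynolate 5 (not isolated)
Conditions: n-BuLi, THF, −78 °C; LiOOt-Bu (from t-BuOOH and LiN(SiMe3)2), −78 to 0 °C; TIPSOTf, −78 to 0 °C
Reagents that add atoms: tert-butyl hydroperoxide, CC(C)(C)OO; triisopropylsilyl trifluoromethanesulfonate, CC(C)[Si](OS(=O)(=O)C(F)(F)F)(C(C)C)C(C)C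
Why: Acetylide oxidation to the ynolate by oxygen transfer from lithium tert-butyl peroxide, then O-silylation by the hard, bulky silyl triflate; the isolated trisubstituted alkene is inert to the peroxide anion and the bulky silyl group makes the ynol ether isolable.

Step 3
Reactants: 6 triisopropyl[(5-methylhex-4-en-1-ynyl)oxy]silane; 7 diketene
Product: 9 2-(3-methylbut-2-enyl)-3-(triisopropylsilyloxy)cyclobut-2-en-1-one, via ketene 8 (not isolated)
Conditions: 7 cracked at 550 °C (hot quartz tube, N2 stream), ketene gas passed in excess into 6 in CH2Cl2, 0 °C; surplus gas led into a scrubber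
Reagents that add atoms: none
Why: Ketene–ynol ether (2+2) cycloaddition, known for siloxyalkynes; the alkyne carbon remote from oxygen bonds to the ketene carbonyl carbon, so the prenyl group ends on C2 and the silyloxy group on C3. Each molecule of 7 cracks to two of 8, one of which is taken up per molecule of 6 while the other leaves with the N2 stream.

Step 4
Reactants: 9 2-(3-methylbut-2-enyl)-3-(triisopropylsilyloxy)cyclobut-2-en-1-one; 6 triisopropyl[(5-methylhex-4-en-1-ynyl)oxy]silane
Product: 14 2,4-bis(3-methylbut-2-enyl)-3,5-bis(triisopropylsilyloxy)phenol, via vinylketene 10 (not isolated), via vinylcyclobutenone 11 (not isolated), via dienylketene 12 (not isolated), via cyclohexadienone 13 (not isolated)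
Conditions: 6 (1.3 equiv), toluene, 80 °C then 110 °C, sealed tube, N2
Reagents that add atoms: none
Why: Danheiser benzannulation in its siloxyalkyne form: on heating, 9 opens by four-electron electrocyclic cleavage of the C1–C4 bond to vinylketene 10. The nucleophilic, prenyl-bearing carbon of 6 attacks the ketene carbonyl carbon and (2+2) cycloaddition across the ketene C=C bond gives 11, forming the future C5–C6 and C7–C8 bonds. Four-electron opening of 11 gives dienylketene 12, which closes ring A by thermal six-electron electrocyclization between the ketene carbon and the terminal CH2 (future C4a–C5 bond), and dienone 13 tautomerizes to phenol 14. The closest known reaction type is the union of simple cyclobutenones with triisopropylsilyl ynol ethers to resorcinol monosilyl ethers; the 3-silyloxy group on the cyclobutenone is the less tested variable here. No stereocenter is formed that persists (11 is racemic and transient). The selectivity needed is the regiochemistry of the (2+2) step, secured by the matched polarity of ynol ether (carbon remote from oxygen nucleophilic) and ketene (carbonyl carbon electrophilic), which puts the alkyne prenyl group next to the new hydroxyl and the silyloxy carbon between the two prenyl groups. The cyclizable geometry of 12 is reached because opening of 11 is reversible, and the bulky silyl groups and the excess of 6 should limit acylation of 14 by 10.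

Step 5
Reactants: 14 2,4-bis(3-methylbut-2-enyl)-3,5-bis(triisopropylsilyloxy)phenol
Product: 15 1-(methoxymethoxy)-2,4-bis(3-methylbut-2-enyl)-3,5-bis(triisopropylsilyloxy)benzene
Conditions: MOMCl, iPr2NEt, CH2Cl2, 0 °C to rt
Reagents that add atoms: chloromethyl methyl ether, COCCl
Why: O-alkylation of the single free phenol; the acetal is a strong ortho-director for step 6 and survives organolithium, fluoride and hydroxide.

Step 6
Reactants: 15 1-(methoxymethoxy)-2,4-bis(3-methylbut-2-enyl)-3,5-bis(triisopropylsilyloxy)benzene
Product: 17 1-[2-(methoxymethoxy)-3,5-bis(3-methylbut-2-enyl)-4,6-bis(triisopropylsilyloxy)phenyl]ethanone, via aryllithium 16 (not isolated)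
Conditions: s-BuLi, TMEDA, THF, −78 °C; MeC(O)N(OMe)Me, −78 to 0 °C; then H2O
Reagents that add atoms: N-methoxy-N-methylacetamide, CC(=O)N(C)OC
Why: Directed ortho-metalation at the only ring C–H, which lies between the coordinating acetal oxygen and a silyloxy group, followed by Weinreb ketone synthesis, whose chelated tetrahedral adduct stops at the ketone; −78 °C is chosen to hold back oxygen-to-carbon silyl migration and benzylic-allylic deprotonation.

Step 7
Reactants: 17 1-[2-(methoxymethoxy)-3,5-bis(3-methylbut-2-enyl)-4,6-bis(triisopropylsilyloxy)phenyl]ethanone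
Product: 18 1-[2,4-dihydroxy-6-(methoxymethoxy)-3,5-bis(3-methylbut-2-enyl)phenyl]ethanone
Conditions: Bu4NF, AcOH, THF, 0 °C
Reagents that add atoms: none
Why: Fluoride cleavage of both aryl silyl ethers, made easy by the ortho and para acyl group; acetic acid buffers the phenoxides, and the acetal and the alkenes are untouched.

Step 8
Reactants: 18 1-[2,4-dihydroxy-6-(methoxymethoxy)-3,5-bis(3-methylbut-2-enyl)phenyl]ethanone
Product: 19 1-[2-hydroxy-4,6-bis(methoxymethoxy)-3,5-bis(3-methylbut-2-enyl)phenyl]ethanone
Conditions: MOMCl (1.1 equiv), iPr2NEt, CH2Cl2, 0 °C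
Reagents that add atoms: chloromethyl methyl ether, COCCl
Why: Selective O-alkylation of the para hydroxyl; the ortho hydroxyl is held in a hydrogen bond to the acetyl carbonyl and should stay free, as is usual for 2,4-dihydroxyaryl ketones.

Step 9
Reactants: 20 1-(4-bromo-2-hydroxyphenyl)ethanone
Product: 21 7-bromo-2,2-dimethylchroman-4-one
Conditions: acetone, pyrrolidine, MeOH, reflux
Reagents that add atoms: acetone, CC(C)=O
Why: Kabbe chromanone synthesis (enamine aldol condensation, then oxa-Michael closure of the phenol); the bromine para to the acetyl group becomes C7 without ambiguity.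

Step 10
Reactants: 21 7-bromo-2,2-dimethylchroman-4-one
Product: 22 7-bromo-2,2-dimethylchroman-4-ol (racemic)
Conditions: NaBH4, MeOH, 0 °C
Reagents that add atoms: none
Why: Hydride reduction of the aryl ketone; the new center is formed racemic and is removed in step 11.

Step 11
Reactants: 22 7-bromo-2,2-dimethylchroman-4-ol
Product: 23 7-bromo-2,2-dimethyl-2H-chromene
Conditions: TsOH·H2O (cat.), toluene, reflux, Dean–Stark
Reagents that add atoms: none
Why: Acid-catalysed dehydration through the benzylic cation gives the conjugated chromene double bond, the standard completion of the chromanone route to 2,2-dimethylchromenes.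

Step 12
Reactants: 23 7-bromo-2,2-dimethyl-2H-chromene
Product: 25 2,2-dimethyl-2H-chromene-7-carbaldehyde, via aryllithium 24 (not isolated)
Conditions: n-BuLi, THF, −78 °C; DMF, −78 °C to rt; then H2O
Reagents that add atoms: N,N-dimethylformamide, CN(C)C=O
Why: Bromine–lithium exchange followed by formylation with a formamide (Bouveault aldehyde synthesis); the chromene has no acidic proton that competes at −78 °C.

Step 13
Reactants: 19 1-[2-hydroxy-4,6-bis(methoxymethoxy)-3,5-bis(3-methylbut-2-enyl)phenyl]ethanone; 25 2,2-dimethyl-2H-chromene-7-carbaldehyde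
Product: 26 (E)-3-(2,2-dimethyl-2H-chromen-7-yl)-1-[2-hydroxy-4,6-bis(methoxymethoxy)-3,5-bis(3-methylbut-2-enyl)phenyl]prop-2-en-1-one
Conditions: KOH (50% aq), EtOH, rt
Reagents that add atoms: none
Why: Claisen–Schmidt condensation of a methyl ketone with a non-enolizable aldehyde; E1cB dehydration gives the E-enone, and acetals, prenyl groups and the chromene are stable to hydroxide.

Step 14
Reactants: 26 (E)-3-(2,2-dimethyl-2H-chromen-7-yl)-1-[2-hydroxy-4,6-bis(methoxymethoxy)-3,5-bis(3-methylbut-2-enyl)phenyl]prop-2-en-1-one
Product: 27 2-(2,2-dimethyl-2H-chromen-7-yl)-3-hydroxy-5,7-bis(methoxymethoxy)-6,8-bis(3-methylbut-2-enyl)-4H-chromen-4-one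
Conditions: H2O2 (30% aq), NaOH (aq), MeOH/THF, 0 °C to rt
Reagents that add atoms: hydrogen peroxide, OO
Why: Algar–Flynn–Oyamada reaction: the phenoxide closes 6-endo on the enone β-carbon, the α-carbon is hydroxylated by the peroxide and the ring is dehydrogenated to the flavonol in the same pot; alkaline peroxide attacks only the electron-poor enone, and the low temperature is meant to favour the flavonol over the aurone.

Step 15
Reactants: 27 2-(2,2-dimethyl-2H-chromen-7-yl)-3-hydroxy-5,7-bis(methoxymethoxy)-6,8-bis(3-methylbut-2-enyl)-4H-chromen-4-one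
Product: 28 2-(2,2-dimethyl-2H-chromen-7-yl)-3,5,7-trihydroxy-6,8-bis(3-methylbut-2-enyl)-4H-chromen-4-one
Conditions: HCl (3 M aq), MeOH/THF, 40 °C
Reagents that add atoms: none
Why: Acid-catalysed acetal exchange with methanol, the usual last step for methoxymethyl-protected prenylated flavonoids; the ether peri to the carbonyl leaves first and the mild temperature is chosen to spare the prenyl groups and the chromene.

## Compound list

1 | 1-bromo-3-methylbut-2-ene (prenyl bromide) | CC(C)=CCBr | starting material
2 | ethynylmagnesium bromide | C#C[Mg]Br | starting material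
3 | 5-methylhex-4-en-1-yne | C#CCC=C(C)C | intermediate
4 | (5-methylhex-4-en-1-ynyl)lithium | [Li]C#CCC=C(C)C | intermediate (not isolated)
5 | lithium 5-methylhex-4-en-1-yn-1-olate | [Li]OC#CCC=C(C)C | intermediate (not isolated)
6 | triisopropyl[(5-methylhex-4-en-1-ynyl)oxy]silane | CC(C)=CCC#CO[Si](C(C)C)(C(C)C)C(C)C | intermediate
7 | diketene (4-methylideneoxetan-2-one) | C=C1CC(=O)O1 | starting material
8 | ketene (ethenone) | C=C=O | intermediate (not isolated)
9 | 2-(3-methylbut-2-enyl)-3-(triisopropylsilyloxy)cyclobut-2-en-1-one | O=C1CC(O[Si](C(C)C)(C(C)C)C(C)C)=C1CC=C(C)C | intermediate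
10 | 2-(3-methylbut-2-enyl)-3-(triisopropylsilyloxy)buta-1,3-dien-1-one | O=C=C(CC=C(C)C)C(=C)O[Si](C(C)C)(C(C)C)C(C)C | intermediate (not isolated)
11 | 2,4-bis(3-methylbut-2-enyl)-3-(triisopropylsilyloxy)-4-[1-(triisopropylsilyloxy)ethenyl]cyclobut-2-en-1-one (racemic) | O=C1C(CC=C(C)C)=C(O[Si](C(C)C)(C(C)C)C(C)C)C1(CC=C(C)C)C(=C)O[Si](C(C)C)(C(C)C)C(C)C | intermediate (not isolated)
12 | (3E)-2,4-bis(3-methylbut-2-enyl)-3,5-bis(triisopropylsilyloxy)hexa-1,3,5-trien-1-one | O=C=C(CC=C(C)C)/C(O[Si](C(C)C)(C(C)C)C(C)C)=C(CC=C(C)C)\C(=C)O[Si](C(C)C)(C(C)C)C(C)C | intermediate (not isolated)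
13 | 2,4-bis(3-methylbut-2-enyl)-3,5-bis(triisopropylsilyloxy)cyclohexa-2,4-dien-1-one | O=C1CC(O[Si](C(C)C)(C(C)C)C(C)C)=C(CC=C(C)C)C(O[Si](C(C)C)(C(C)C)C(C)C)=C1CC=C(C)C | intermediate (not isolated)
14 | 2,4-bis(3-methylbut-2-enyl)-3,5-bis(triisopropylsilyloxy)phenol | CC(C)=CCc1c(O)cc(O[Si](C(C)C)(C(C)C)C(C)C)c(CC=C(C)C)c1O[Si](C(C)C)(C(C)C)C(C)C | intermediate
15 | 1-(methoxymethoxy)-2,4-bis(3-methylbut-2-enyl)-3,5-bis(triisopropylsilyloxy)benzene | COCOc1cc(O[Si](C(C)C)(C(C)C)C(C)C)c(CC=C(C)C)c(O[Si](C(C)C)(C(C)C)C(C)C)c1CC=C(C)C | intermediate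
16 | [2-(methoxymethoxy)-3,5-bis(3-methylbut-2-enyl)-4,6-bis(triisopropylsilyloxy)phenyl]lithium | [Li]c1c(OCOC)c(CC=C(C)C)c(O[Si](C(C)C)(C(C)C)C(C)C)c(CC=C(C)C)c1O[Si](C(C)C)(C(C)C)C(C)C | intermediate (not isolated)
17 | 1-[2-(methoxymethoxy)-3,5-bis(3-methylbut-2-enyl)-4,6-bis(triisopropylsilyloxy)phenyl]ethanone | CC(=O)c1c(OCOC)c(CC=C(C)C)c(O[Si](C(C)C)(C(C)C)C(C)C)c(CC=C(C)C)c1O[Si](C(C)C)(C(C)C)C(C)C | intermediate
18 | 1-[2,4-dihydroxy-6-(methoxymethoxy)-3,5-bis(3-methylbut-2-enyl)phenyl]ethanone | CC(=O)c1c(OCOC)c(CC=C(C)C)c(O)c(CC=C(C)C)c1O | intermediate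
19 | 1-[2-hydroxy-4,6-bis(methoxymethoxy)-3,5-bis(3-methylbut-2-enyl)phenyl]ethanone | CC(=O)c1c(OCOC)c(CC=C(C)C)c(OCOC)c(CC=C(C)C)c1O | intermediate
20 | 1-(4-bromo-2-hydroxyphenyl)ethanone | CC(=O)c1ccc(Br)cc1O | starting material
21 | 7-bromo-2,2-dimethylchroman-4-one | CC1(C)CC(=O)c2ccc(Br)cc2O1 | intermediate
22 | 7-bromo-2,2-dimethylchroman-4-ol (racemic) | CC1(C)CC(O)c2ccc(Br)cc2O1 | intermediate
23 | 7-bromo-2,2-dimethyl-2H-chromene | CC1(C)C=Cc2ccc(Br)cc2O1 | intermediate
24 | (2,2-dimethyl-2H-chromen-7-yl)lithium | [Li]c1ccc2C=CC(C)(C)Oc2c1 | intermediate (not isolated)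
25 | 2,2-dimethyl-2H-chromene-7-carbaldehyde | O=Cc1ccc2C=CC(C)(C)Oc2c1 | intermediate
26 | (E)-3-(2,2-dimethyl-2H-chromen-7-yl)-1-[2-hydroxy-4,6-bis(methoxymethoxy)-3,5-bis(3-methylbut-2-enyl)phenyl]prop-2-en-1-one | O=C(/C=C/c1ccc2C=CC(C)(C)Oc2c1)c1c(OCOC)c(CC=C(C)C)c(OCOC)c(CC=C(C)C)c1O | intermediate
27 | 2-(2,2-dimethyl-2H-chromen-7-yl)-3-hydroxy-5,7-bis(methoxymethoxy)-6,8-bis(3-methylbut-2-enyl)-4H-chromen-4-one | COCOc1c(CC=C(C)C)c(OCOC)c(CC=C(C)C)c2oc(-c3ccc4C=CC(C)(C)Oc4c3)c(O)c(=O)c12 | intermediate
28 | 2-(2,2-dimethyl-2H-chromen-7-yl)-3,5,7-trihydroxy-6,8-bis(3-methylbut-2-enyl)-4H-chromen-4-one | CC(C)=CCc1c(O)c(CC=C(C)C)c2oc(-c3ccc4c(c3)OC(C)(C)C=C4)c(O)c(=O)c2c1O | target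

## Step count and risks

Total: 15 steps. Longest linear sequence: 11 steps (steps 1–8 and 13–15); steps 9–12 form the four-step side branch to aldehyde 25.

**Step 4 (key step).** The donor-substituted cyclobutenone may open too slowly at temperatures the siloxyalkyne tolerates. The electron-rich vinylketene may dimerize or acylate the product phenol faster than it is intercepted by the alkyne. The closure of the dienylketene may stall if the reversible ring opening does not feed the cyclizable geometry.
Fallback: ring A is not built but bought, and the prenyl groups are put on by known, less selective chemistry. It sets out from bromide 1 and purchased 1-(2,4,6-trihydroxyphenyl)ethanone. Double C-alkylation in aqueous KOH should give, after separation from mono- and over-alkylated material, 1-[2,4,6-trihydroxy-3,5-bis(3-methylbut-2-enyl)phenyl]ethanone F1. Bis-protection with MOMCl and iPr2NEt, which leaves one chelated hydroxyl free, rejoins the route at 19.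

**Step 6.** Deprotonation may occur at the benzylic-allylic CH2 of the neighbouring prenyl group instead of the crowded ring position. The ortho-lithiated silyl ether may undergo oxygen-to-carbon silyl migration on warming. The hindered aryllithium may enolize the Weinreb amide and return 15.
Fallback: no organolithium. It sets out from phenol 14. Magnesium-mediated ortho-formylation (MgCl2, Et3N, paraformaldehyde, MeCN, reflux) should give 2-hydroxy-3,5-bis(3-methylbut-2-enyl)-4,6-bis(triisopropylsilyloxy)benzaldehyde F2. Excess MeMgBr then gives 1-[2-hydroxy-3,5-bis(3-methylbut-2-enyl)-4,6-bis(triisopropylsilyloxy)phenyl]ethanol F3 (racemic). MnO2 oxidation gives 1-[2-hydroxy-3,5-bis(3-methylbut-2-enyl)-4,6-bis(triisopropylsilyloxy)phenyl]ethanone F4. Alkylation of the chelated hydroxyl (NaH, MOMCl, DMF) rejoins the route at 17.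

**Step 14.** The 6'-substituent twists the enone, so the phenoxide may close 5-exo on the α-carbon and lead to the aurone. Baeyer–Villiger-type cleavage of the electron-rich aryl ketone by the peroxide is a second loss channel.
Fallback: epoxidation and ring closure are separated. It sets out from chalcone 26. Capping the 2'-hydroxyl (NaH, MOMCl) gives (E)-3-(2,2-dimethyl-2H-chromen-7-yl)-1-[2,4,6-tris(methoxymethoxy)-3,5-bis(3-methylbut-2-enyl)phenyl]prop-2-en-1-one F5. Weitz–Scheffer epoxidation (H2O2, NaOH) gives the racemic trans epoxide [3-(2,2-dimethyl-2H-chromen-7-yl)oxiran-2-yl][2,4,6-tris(methoxymethoxy)-3,5-bis(3-methylbut-2-enyl)phenyl]methanone F6. Acid in methanol removes the acetals and lets the freed phenol open the epoxide 6-endo at the benzylic carbon. This gives the racemic trans dihydroflavonol 2-(2,2-dimethyl-2H-chromen-7-yl)-3,5,7-trihydroxy-6,8-bis(3-methylbut-2-enyl)chroman-4-one F7. Base-mediated dehydrogenation by air (K2CO3, aqueous MeOH) rejoins the route at 28.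

**Step 15.** Cleaving the acetal on O7, which is flanked by two prenyl groups, may need acid strong enough to add the 5- or 7-hydroxyl to a neighbouring prenyl group (chroman formation) or to hydrate the chromene.
Fallback: the hindered oxygen carries a group removed without acid. It sets out from 18. Allyl bromide and K2CO3 give 1-[2-hydroxy-6-(methoxymethoxy)-3,5-bis(3-methylbut-2-enyl)-4-(prop-2-enyloxy)phenyl]ethanone F8. Condensation with 25 as in step 13 gives (E)-3-(2,2-dimethyl-2H-chromen-7-yl)-1-[2-hydroxy-6-(methoxymethoxy)-3,5-bis(3-methylbut-2-enyl)-4-(prop-2-enyloxy)phenyl]prop-2-en-1-one F9. Oxidative cyclization as in step 14 gives 2-(2,2-dimethyl-2H-chromen-7-yl)-3-hydroxy-5-(methoxymethoxy)-6,8-bis(3-methylbut-2-enyl)-7-(prop-2-enyloxy)-4H-chromen-4-one F10. Deallylation with the zerovalent palladium complex Pd(PPh3)4 and morpholine gives 2-(2,2-dimethyl-2H-chromen-7-yl)-3,7-dihydroxy-5-(methoxymethoxy)-6,8-bis(3-methylbut-2-enyl)-4H-chromen-4-one F11. Its remaining peri acetal should fall to dilute HCl in MeOH at room temperature, rejoining the route at 28.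

## Further compounds

F1 | step 4 | 1-[2,4,6-trihydroxy-3,5-bis(3-methylbut-2-enyl)phenyl]ethanone | CC(=O)c1c(O)c(CC=C(C)C)c(O)c(CC=C(C)C)c1O
F2 | step 6 | 2-hydroxy-3,5-bis(3-methylbut-2-enyl)-4,6-bis(triisopropylsilyloxy)benzaldehyde | O=Cc1c(O)c(CC=C(C)C)c(O[Si](C(C)C)(C(C)C)C(C)C)c(CC=C(C)C)c1O[Si](C(C)C)(C(C)C)C(C)C
F3 | step 6 | 1-[2-hydroxy-3,5-bis(3-methylbut-2-enyl)-4,6-bis(triisopropylsilyloxy)phenyl]ethanol (racemic) | CC(O)c1c(O)c(CC=C(C)C)c(O[Si](C(C)C)(C(C)C)C(C)C)c(CC=C(C)C)c1O[Si](C(C)C)(C(C)C)C(C)C
F4 | step 6 | 1-[2-hydroxy-3,5-bis(3-methylbut-2-enyl)-4,6-bis(triisopropylsilyloxy)phenyl]ethanone | CC(=O)c1c(O)c(CC=C(C)C)c(O[Si](C(C)C)(C(C)C)C(C)C)c(CC=C(C)C)c1O[Si](C(C)C)(C(C)C)C(C)C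
F5 | step 14 | (E)-3-(2,2-dimethyl-2H-chromen-7-yl)-1-[2,4,6-tris(methoxymethoxy)-3,5-bis(3-methylbut-2-enyl)phenyl]prop-2-en-1-one | O=C(/C=C/c1ccc2C=CC(C)(C)Oc2c1)c1c(OCOC)c(CC=C(C)C)c(OCOC)c(CC=C(C)C)c1OCOC
F6 | step 14 | trans-[3-(2,2-dimethyl-2H-chromen-7-yl)oxiran-2-yl][2,4,6-tris(methoxymethoxy)-3,5-bis(3-methylbut-2-enyl)phenyl]methanone (racemic, one enantiomer drawn) | O=C([C@H]1O[C@@H]1c1ccc2C=CC(C)(C)Oc2c1)c1c(OCOC)c(CC=C(C)C)c(OCOC)c(CC=C(C)C)c1OCOC
F7 | step 14 | trans-2-(2,2-dimethyl-2H-chromen-7-yl)-3,5,7-trihydroxy-6,8-bis(3-methylbut-2-enyl)chroman-4-one (racemic, one enantiomer drawn) | O=C1c2c(O)c(CC=C(C)C)c(O)c(CC=C(C)C)c2O[C@H](c2ccc3C=CC(C)(C)Oc3c2)[C@H]1O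
F8 | step 15 | 1-[2-hydroxy-6-(methoxymethoxy)-3,5-bis(3-methylbut-2-enyl)-4-(prop-2-enyloxy)phenyl]ethanone | CC(=O)c1c(OCOC)c(CC=C(C)C)c(OCC=C)c(CC=C(C)C)c1O
F9 | step 15 | (E)-3-(2,2-dimethyl-2H-chromen-7-yl)-1-[2-hydroxy-6-(methoxymethoxy)-3,5-bis(3-methylbut-2-enyl)-4-(prop-2-enyloxy)phenyl]prop-2-en-1-one | O=C(/C=C/c1ccc2C=CC(C)(C)Oc2c1)c1c(OCOC)c(CC=C(C)C)c(OCC=C)c(CC=C(C)C)c1O
F10 | step 15 | 2-(2,2-dimethyl-2H-chromen-7-yl)-3-hydroxy-5-(methoxymethoxy)-6,8-bis(3-methylbut-2-enyl)-7-(prop-2-enyloxy)-4H-chromen-4-one | COCOc1c(CC=C(C)C)c(OCC=C)c(CC=C(C)C)c2oc(-c3ccc4C=CC(C)(C)Oc4c3)c(O)c(=O)c12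
F11 | step 15 | 2-(2,2-dimethyl-2H-chromen-7-yl)-3,7-dihydroxy-5-(methoxymethoxy)-6,8-bis(3-methylbut-2-enyl)-4H-chromen-4-one | COCOc1c(CC=C(C)C)c(O)c(CC=C(C)C)c2oc(-c3ccc4C=CC(C)(C)Oc4c3)c(O)c(=O)c12
A1 | alternative 1 | 4-oxo-5,7-bis(2-methylbut-3-en-2-yloxy)-2-[3-(2-methylbut-3-yn-2-yloxy)phenyl]-4H-chromen-3-yl benzoate | C=CC(C)(C)Oc1cc(OC(C)(C)C=C)c2c(=O)c(OC(=O)c3ccccc3)c(-c3cccc(OC(C)(C)C#C)c3)oc2c1
A2 | alternative 1 | 3-benzoate of the target | CC(C)=CCc1c(O)c(CC=C(C)C)c2oc(-c3ccc4c(c3)OC(C)(C)C=C4)c(OC(=O)c3ccccc3)c(=O)c2c1O
A3 | alternative 2 | 2-acetyl-3,5,7-tris(methoxymethoxy)-6,8-bis(3-methylbut-2-enyl)-4H-chromen-4-one | CC(=O)c1oc2c(CC=C(C)C)c(OCOC)c(CC=C(C)C)c(OCOC)c2c(=O)c1OCOC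
A4 | alternative 2 | 3-(ethoxymethylidene)-6-methylhept-5-en-2-one (double-bond geometry not fixed) | CCOC=C(CC=C(C)C)C(C)=O
A5 | alternative 2 | 2-[3-hydroxy-4-(3-methylbut-2-enyl)phenyl]-3,5,7-tris(methoxymethoxy)-6,8-bis(3-methylbut-2-enyl)-4H-chromen-4-one | CC(C)=CCc1ccc(-c2oc3c(CC=C(C)C)c(OCOC)c(CC=C(C)C)c(OCOC)c3c(=O)c2OCOC)cc1O
A6 | alternative 3 | ethyl 2-acetyl-5-methylhex-4-enoate (racemic) | CCOC(=O)C(CC=C(C)C)C(C)=O
A7 | alternative 3 | ethyl 5-methylhex-4-enoate | CCOC(=O)CCC=C(C)C
A8 | alternative 3 | 2,4-bis(3-methylbut-2-enyl)benzene-1,3,5-triol | CC(C)=CCc1c(O)cc(O)c(CC=C(C)C)c1O
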